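Atoms are numbered as in ent-kaurane throughout. Ring A: C1–C5 and C10. Lactone: C10, C20, O, C7, C8, C9. Ring C: C8, C9, C11–C14. Ring D: C8, C15, C16, C13, C14.

## Analysis of the target

Compound 35 is a 6,7-seco-ent-kaurane of the spirolactone type. Ring A (C1 ketone, C2=C3, C4 gem-dimethyl, C5 carrying C6H2OH) is spiro-joined at C10 to a δ-lactone, which is cis-fused along C8–C9 to ring C. Ring D bridges ring C to a bicyclo[3.2.1]octane with the C15 ketone and the C16 methyl carbinol in the two-carbon bridge. The six stereocentres are (5R,8S,9S,10S,13R,16S): C6 and C20 are cis on ring A, H9 and C15 are cis across the C8–C9 fusion, C16 leaves C13 on the face of ring C from which C15 leaves C8, and the C16 hydroxyl lies on the exo face of ring D (toward C14, away from C11–C12). C10 and C8 are quaternary and flank C9, and C16 is fully substituted. The sensitive groups are the enone (a free O6 can reach C3), the non-enolisable β-keto lactone C7–C8–C15 (retro-Claisen cleavage by nucleophiles) and the tertiary α-ketol (acyloin shift). The difficulty lies in the congestion along C10–C9–C8, in two primary oxygens (O6, O20) that sit cis on neighbouring carbons and must be told apart, and in the C15/C16 pair, a 1,2-dioxygenated unit that normal carbonyl polarity cannot assemble. The strategy rests on this pair: C15 and C16 bridge C8 and C13, which are 1,3-related on ring C, so an aldehyde carbon on C8 and an ethynyl group on C13 lie side by side when both are axial, and joining them needs only a reversal of the aldehyde's polarity.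

## Retrosynthetic reasoning

**End-game adjustments (35 ⇐ 34 ⇐ 33 ⇐ 32).** No skeletal bond is cut here. The C2=C3 bond goes back to the saturated ketone 33 (IBX dehydrogenation forward), the C1 carbonyl to the dioxolane 32, and O6 stays silylated as far as 34. The order is forced: IBX oxidises a free primary alcohol, so O6 is unmasked last, and the dioxolane has to fall while the silyl ether stays, which is why O6 carries an acid-stable tert-butyldiphenylsilyl group.

**C16–O and C17–H (32 ⇐ 31 ⇐ 29).** The tertiary ketol is the Markovnikov hydrate of the exocyclic enone 29. A radical hydration delivers hydrogen to C17 and oxygen to C16 from the open exo face. The C11=C12 alkene is hydrogenated afterwards, because hydrogenation first would also reduce the conjugated alkene.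

**C15–C16, the key disconnection (29 ⇐ 28).** This bond joins two carbons that are both electrophilic in their natural synthons, so it is cut with polarity reversal: C15 as an acyl anion (the aldehyde of 28 under carbene catalysis) and C16 as the inner carbon of a terminal alkyne. Cutting C8–C15 or C13–C16 instead would mean forming a quaternary or a bridgehead bond late. Cutting C15–C16 leaves two substituents that an earlier cycloaddition can place 1,3-cis. The forward step is redox-neutral, adds no atoms and gives the enone needed for the hydration.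

**Oxidation level and alkyne terminus (28 ⇐ 27 ⇐ 26).** The aldehyde comes from the C15 alcohol, and the terminal alkyne from its trimethylsilyl derivative. The silyl group is removed before oxidation, because methoxide would deformylate the β-formyl lactone.

**C8–C9 and C13–C14 (26 ⇐ 25).** An ester-tethered intramolecular Diels–Alder reaction forms the lactone and ring C together. The tether fixes the regiochemistry, which an intermolecular reaction would not give because the conjugating alkynyl group would direct the other way. The (9E,12Z) diene geometry with the ester carbonyl endo places H9, C15 and the alkyne on one face. C15 is kept as CH2OH in 25 so that the tether carbonyl, and not a formyl group, is the endo director.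

**Dienophile and diene (25 ⇐ 22 + 23; 22 ⇐ 18 + 21).** The 2-(hydroxymethyl)acrylate is made on the substrate from the phosphonoacetate 22 and two molecules of formaldehyde 23, so O15 needs no protecting group. The C11–C12 bond is cut to the (E)-alkenylboronate 18 and the (Z)-chloroenyne 21, each of which carries its geometry into the coupling.

**Telling O6 and O20 apart (18 ⇐ 17 ⇐ 16 ⇐ 14 ⇐ 12 + 13; 12 ⇐ 11).** The ester of 11 is reduced to O20–H and acylated at once with acid 13, an ozone-stable latent dienophile. Only then is O6 made, by ozonolysis of the styryl group, and silylated. The two primary alcohols are therefore never free together, and no γ-lactone can form between them.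

**C10–C9 and the C1 mask (11 ⇐ 10 ⇐ 8 + 9).** The quaternary centre comes from electrophilic alkynylation of the β-keto ester 8 with 9, anti to the C5 substituent. The ester becomes C20 (cis to C6) and the ethynyl group becomes C9≡C11 (trans to C6). The dioxolane is put on before the hydride reduction and serves again in the key step.

**C5–C6 and ring A (8 ⇐ 6 + 7; 6 ⇐ 3 ⇐ 1 + 2).** The only stereocentre not set by the substrate is C5. It comes from a catalytic asymmetric conjugate addition of the alkenylboronic acid 7 to the alkylidene β-keto ester 6. In 6 the ester fixes the position of the later enolate, and the gem-dimethyl group prevents aromatisation. 6 comes from ketone 1 and carbonate 2 through 3.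

**The Z-enyne (21 ⇐ 19 + 20).** One Sonogashira coupling of 19 with 20, with retention of the Z geometry.

## Alternatives that were turned down

**Alternative 1:** Disconnection of C10–C20. In the forward step the ring A enone A1 (C2 ketone, C1=C10, vinyl on C10, O6 as a (bromomethyl)dimethylsilyl ether) gives, under tin hydride chain conditions, an α-silyl radical at C20 that adds 6-exo to C10 and forms the cis-fused siloxane A2. Oxidative cleavage of C–Si would then free O20.
- For: C20 is delivered from O6, so the cis relation of C6 and C20 at the quaternary centre is enforced by the ring and not by facial selectivity. On this point it is stronger than step 4 of the chosen route.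
- Against: the carbonyl that activates C10 ends at C2, with C1 as CH2, so a 1,2-carbonyl transposition over several steps is needed. The C–Si oxidation frees O6 and O20 together, which brings back the differentiation problem. Stoichiometric tin is used. The step solves only C10, so the lactone, ring C and ring D are still to be made.
- Comparison: the chosen route reaches C10 in one step from a β-keto ester whose ketone is already C1 and whose ester is already C20, keeps O6 and O20 apart by the order of steps, and spends its risk on ring D.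

**Alternative 2:** Disconnection of C8–C9 and C13–C14 as the central step. Heating the triene A3 closes the lactone and ring C to A4.
- For: two rings, two bonds and three stereocentres in one stereospecific step. This is more complexity per step than the hydroacylation (one ring, one bond, no stereocentre), and the same cycloaddition is kept in the chosen route as step 14.
- Against, as the step that carries the strategy: A4 has no ring D, and the like-polarity C15–C16 bond remains unsolved. A4 carries two primary tert-butyldimethylsilyl ethers, of which the more hindered neopentyl one on O15 would have to go first. Its free C1 ketone would compete in any nucleophilic closure of ring D.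
- Comparison: the chosen strategy uses the cycloaddition with O15 free, a TBDPS group on O6 and a dioxolane on C1, and adds the atom-economical ring D closure.

**Alternative 3:** Disconnection of C8–C14 and C9–C11. Buta-1,3-diene A6 adds across C8=C9 of the spiro 2-acyl unsaturated lactone A5 under aluminium Lewis acid catalysis and gives the cis-fused adduct A7, with C15 as a thioester on quaternary C8.
- For: a doubly activated dienophile that reacts at low temperature, a convergent intermolecular step, C15 already at the acid level (Fukuyama reduction to the aldehyde), and no Z-enyne or 170 °C step. It is stronger on reactivity and convergence.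
- Against: A6 leaves C12=C13 without a substituent at C13. The ethynyl group, cis to C15, would have to be added to an alkene whose two carbons are barely differentiated. A 2-substituted diene would place its substituent at C12 (para to C8), not at C13. Facial selectivity on A5 rests on ring A alone.
- Comparison: the tethered cycloaddition of the chosen route delivers the C13 ethynyl group in the right relative configuration, because the tether fixes regiochemistry and the diene geometry fixes C13.

Key step: step 17

Remark on the chemistry: the sense of induction in step 3 is assumed to follow that of the rhodium/BINAP addition to cyclohex-2-en-1-one, which calls for (R)-BINAP; if it is the opposite, (S)-BINAP is used and nothing else changes.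

## Route

Step 1
Reactants: 1 4,4-dimethylcyclohexan-1-one; 2 dimethyl carbonate
Product: 3 methyl 5,5-dimethyl-2-oxocyclohexane-1-carboxylate
Conditions: NaH, THF, reflux; aq. HCl
Reagents that add atoms: none
Why: Claisen-type C-acylation of the ketone enolate by the carbonate, driven by formation of the stabilised β-keto ester enolate; the ester carbon is the future C20.

Step 2
Reactants: 3 methyl 5,5-dimethyl-2-oxocyclohexane-1-carboxylate
Product: 6 methyl 3,3-dimethyl-6-oxocyclohex-1-ene-1-carboxylate, via α-phenylselanyl keto ester 4 (not isolated), via selenoxide 5 (not isolated)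
Conditions: PhSeCl, pyridine, CH2Cl2, 0 °C; then 30% H2O2, 0 °C to rt
Reagents that add atoms: none
Why: Selenenylation at the doubly activated carbon, oxidation and selenoxide syn-elimination toward the only ring carbon with a β-hydrogen; the gem-dimethyl group blocks tautomerisation to a phenol, so 6 should be isolable.

Step 3
Reactants: 6 methyl 3,3-dimethyl-6-oxocyclohex-1-ene-1-carboxylate; 7 (E)-(2-phenylethenyl)boronic acid
Product: 8 methyl (6S)-5,5-dimethyl-2-oxo-6-[(E)-2-phenylethenyl]cyclohexane-1-carboxylate (C1 epimers and enol)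
Conditions: [Rh(OH)((R)-binap)]2 (3 mol %), 1,4-dioxane/H2O 10:1, 40 °C
Reagents that add atoms: none
Why: Rhodium-catalysed asymmetric 1,4-addition of an alkenylboronic acid (Hayashi–Miyaura reaction); the two carbonyl groups make the neopentyl β-carbon reactive and fix where the enolate forms. The ligand selects the enone face and so sets C5 (6S in 8); the styryl group is a masked CH2OH.

Step 4
Reactants: 8 methyl (6S)-5,5-dimethyl-2-oxo-6-[(E)-2-phenylethenyl]cyclohexane-1-carboxylate; 9 1-[(trimethylsilyl)ethynyl]-1,2-benziodoxol-3(1H)-one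
Product: 10 methyl (1S,6R)-1-ethynyl-5,5-dimethyl-2-oxo-6-[(E)-2-phenylethenyl]cyclohexane-1-carboxylate
Conditions: TBAF, THF, −78 °C to rt
Reagents that add atoms: none
Why: Electrophilic α-alkynylation of a β-keto ester enolate by the ethynyl benziodoxolone that fluoride releases from 9 (addition to the alkynyl iodine species, loss of iodobenzoate, 1,2-shift). The reagent comes in anti to the styryl group on C5, so C9 ends trans and the ester (C20) cis to C6, which sets C10.

Step 5
Reactants: 10 methyl (1S,6R)-1-ethynyl-5,5-dimethyl-2-oxo-6-[(E)-2-phenylethenyl]cyclohexane-1-carboxylate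
Product: 11 methyl (6S,7R)-6-ethynyl-8,8-dimethyl-7-[(E)-2-phenylethenyl]-1,4-dioxaspiro[4.5]decane-6-carboxylate
Conditions: HOCH2CH2OH, TsOH·H2O (cat.), benzene, reflux, Dean–Stark
Reagents that add atoms: ethylene glycol, OCCO
Why: Acid-catalysed ketalisation with azeotropic removal of water; the ketone is activated by its electron-poor α-substituents. The dioxolane masks C1 for the hydride step and for the carbene step.

Step 6
Reactants: 11 methyl (6S,7R)-6-ethynyl-8,8-dimethyl-7-[(E)-2-phenylethenyl]-1,4-dioxaspiro[4.5]decane-6-carboxylate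
Product: 12 [(6R,7R)-6-ethynyl-8,8-dimethyl-7-[(E)-2-phenylethenyl]-1,4-dioxaspiro[4.5]decan-6-yl]methanol
Conditions: LiAlH4, THF, 0 °C
Reagents that add atoms: none
Why: Hydride reduction of the ester to the neopentyl alcohol O20–H; ketal, alkyne and styrene are not reduced.

Step 7
Reactants: 12 [(6R,7R)-6-ethynyl-8,8-dimethyl-7-[(E)-2-phenylethenyl]-1,4-dioxaspiro[4.5]decan-6-yl]methanol; 13 2-(diethoxyphosphoryl)acetic acid
Product: 14 [(6R,7R)-6-ethynyl-8,8-dimethyl-7-[(E)-2-phenylethenyl]-1,4-dioxaspiro[4.5]decan-6-yl]methyl 2-(diethoxyphosphoryl)acetate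
Conditions: EDC·HCl, DMAP, CH2Cl2, rt
Reagents that add atoms: none
Why: Steglich esterification; O20 is acylated with an ozone-stable latent dienophile before O6 exists, so the two primary oxygens are never free together.

Step 8
Reactants: 14 [(6R,7R)-6-ethynyl-8,8-dimethyl-7-[(E)-2-phenylethenyl]-1,4-dioxaspiro[4.5]decan-6-yl]methyl 2-(diethoxyphosphoryl)acetate
Product: 16 [(6R,7R)-6-ethynyl-7-(hydroxymethyl)-8,8-dimethyl-1,4-dioxaspiro[4.5]decan-6-yl]methyl 2-(diethoxyphosphoryl)acetate, via C6 aldehyde 15 (not isolated)
Conditions: O3, CH2Cl2/MeOH 4:1, −78 °C (Sudan Red 7B end point); then NaBH4, −78 to 0 °C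
Reagents that add atoms: ozone, [O-][O+]=O
Why: Ozonolysis of the styrene, which reacts far faster than the terminal alkyne, with reductive work-up to the alcohol. Reduction of 15 at low temperature should outrun both epimerisation at C5 and an intramolecular Horner–Wadsworth–Emmons reaction.

Step 9
Reactants: 16 [(6R,7R)-6-ethynyl-7-(hydroxymethyl)-8,8-dimethyl-1,4-dioxaspiro[4.5]decan-6-yl]methyl 2-(diethoxyphosphoryl)acetate
Product: 17 [(6R,7R)-7-{[tert-butyl(diphenyl)silyl]oxymethyl}-6-ethynyl-8,8-dimethyl-1,4-dioxaspiro[4.5]decan-6-yl]methyl 2-(diethoxyphosphoryl)acetate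
Conditions: TBDPSCl, imidazole, DMF, rt
Reagents that add atoms: tert-butyl(chloro)diphenylsilane, CC(C)(C)[Si](Cl)(c1ccccc1)c1ccccc1
Why: Silylation of the primary alcohol; the TBDPS ether is chosen because it survives the acidic ketal hydrolysis of step 20 and covers O6 during the IBX step.

Step 10
Reactants: 17 [(6R,7R)-7-{[tert-butyl(diphenyl)silyl]oxymethyl}-6-ethynyl-8,8-dimethyl-1,4-dioxaspiro[4.5]decan-6-yl]methyl 2-(diethoxyphosphoryl)acetate
Product: 18 [(6S,7R)-7-{[tert-butyl(diphenyl)silyl]oxymethyl}-8,8-dimethyl-6-[(E)-2-(4,4,5,5-tetramethyl-1,3,2-dioxaborolan-2-yl)ethenyl]-1,4-dioxaspiro[4.5]decan-6-yl]methyl 2-(diethoxyphosphoryl)acetate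
Conditions: HBpin, Cp2Zr(H)Cl (10 mol %), Et3N (10 mol %), THF, 60 °C
Reagents that add atoms: pinacolborane, CC1(C)OBOC1(C)C
Why: Zirconium-catalysed syn hydroboration of a terminal alkyne; boron goes to the terminal carbon C11, away from quaternary C10, which gives the E-alkenylboronate (C9=C11).

Step 11
Reactants: 19 (Z)-1,2-dichloroethene; 20 ethynyltrimethylsilane
Product: 21 (Z)-(4-chlorobut-3-en-1-yn-1-yl)trimethylsilane
Conditions: Pd(PPh3)4 (3 mol %), CuI (6 mol %), n-BuNH2, Et2O, rt; 19 in threefold excess
Reagents that add atoms: none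
Why: Sonogashira coupling; with the dichloride in excess only one C–Cl bond reacts, and oxidative addition proceeds with retention, so the Z geometry (C12=C13) is kept.

Step 12
Reactants: 18 [(6S,7R)-7-{[tert-butyl(diphenyl)silyl]oxymethyl}-8,8-dimethyl-6-[(E)-2-(4,4,5,5-tetramethyl-1,3,2-dioxaborolan-2-yl)ethenyl]-1,4-dioxaspiro[4.5]decan-6-yl]methyl 2-(diethoxyphosphoryl)acetate; 21 (Z)-(4-chlorobut-3-en-1-yn-1-yl)trimethylsilane
Product: 22 [(6S,7R)-7-{[tert-butyl(diphenyl)silyl]oxymethyl}-8,8-dimethyl-6-[(1E,3Z)-6-(trimethylsilyl)hexa-1,3-dien-5-yn-1-yl]-1,4-dioxaspiro[4.5]decan-6-yl]methyl 2-(diethoxyphosphoryl)acetate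
Conditions: Pd(OAc)2 (5 mol %), SPhos (10 mol %), K3PO4, THF/H2O, 45 °C
Reagents that add atoms: none
Why: Suzuki–Miyaura coupling of an alkenylboronate with an alkenyl chloride that is activated by conjugation to the alkyne; both partners react with retention, which gives the (9E,12Z)-dienyne.

Step 13
Reactants: 22 [(6S,7R)-7-{[tert-butyl(diphenyl)silyl]oxymethyl}-8,8-dimethyl-6-[(1E,3Z)-6-(trimethylsilyl)hexa-1,3-dien-5-yn-1-yl]-1,4-dioxaspiro[4.5]decan-6-yl]methyl 2-(diethoxyphosphoryl)acetate; 23 formaldehyde
Product: 25 [(6S,7R)-7-{[tert-butyl(diphenyl)silyl]oxymethyl}-8,8-dimethyl-6-[(1E,3Z)-6-(trimethylsilyl)hexa-1,3-dien-5-yn-1-yl]-1,4-dioxaspiro[4.5]decan-6-yl]methyl 2-(hydroxymethyl)prop-2-enoate, via α-(hydroxymethyl)phosphonoacetate 24 (not isolated)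
Conditions: methanol-free aq. HCHO (excess), K2CO3, THF/H2O, rt
Reagents that add atoms: none
Why: Known one-pot hydroxymethylation and Horner–Wadsworth–Emmons sequence of phosphonoacetates with aqueous formaldehyde: the carbanion adds to formaldehyde (C15), the still acidic adduct 24 adds to a second molecule and eliminates phosphate (C8=C14). O15 stays free, and the plain acrylate is the expected minor by-product.

Step 14
Reactants: 25 [(6S,7R)-7-{[tert-butyl(diphenyl)silyl]oxymethyl}-8,8-dimethyl-6-[(1E,3Z)-6-(trimethylsilyl)hexa-1,3-dien-5-yn-1-yl]-1,4-dioxaspiro[4.5]decan-6-yl]methyl 2-(hydroxymethyl)prop-2-enoate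
Product: 26 tricyclic lactone (5R,8S,9S,10S,13S): C1 dioxolane, C5 CH2OTBDPS, spiro C10, δ-lactone cis-fused to cyclohexene ring C (C11=C12), CH2OH (C15) on C8 and C≡C–SiMe3 on C13, both cis to H9
Conditions: toluene (0.005 M), BHT, 170 °C, sealed vessel
Reagents that add atoms: none
Why: Ester-tethered intramolecular Diels–Alder reaction, helped by the gem-disubstitution at C10; it forms C8–C9 and C13–C14 and closes the lactone and ring C. With the tether carbonyl endo the fusion is cis and C15 is exo, hence cis to the two inside groups of the (9E,12Z)-diene, H9 and the slim alkynyl group (this sets C8, C9 and C13 relative to each other). The diene arm should turn toward the C1 dioxolane and away from the equatorial silyloxymethyl group on C5, which sets C9 relative to C10.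

Step 15
Reactants: 26 tricyclic lactone with C15 hydroxyl and C13 (trimethylsilyl)ethynyl group
Product: 27 tricyclic lactone (5R,8S,9S,10S,13S) with C15 hydroxyl and C13 ethynyl group
Conditions: K2CO3, MeOH, 0 °C
Reagents that add atoms: none
Why: Methanolysis of the C(sp)–Si bond; the lactone carbonyl next to quaternary C8 should not be touched at 0 °C. The step comes before oxidation because methoxide would deformylate the β-formyl lactone.

Step 16
Reactants: 27 tricyclic lactone with C15 hydroxyl and C13 ethynyl group
Product: 28 tricyclic lactone (5R,8S,9S,10S,13S) with formyl (C15) on C8 and ethynyl (C16≡C17) on C13, cis to each other; C1 dioxolane, C6 OTBDPS, C11=C12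
Conditions: Dess–Martin periodinane, NaHCO3, CH2Cl2, 0 °C to rt
Reagents that add atoms: none
Why: Dess–Martin oxidation of the neopentyl primary alcohol; the aldehyde has no α-hydrogen and cannot enolise or epimerise, and the buffer protects the ketal.

Step 17
Reactants: 28 tricyclic lactone with C8 formyl and C13 ethynyl groups
Product: 29 tetracyclic 16-methylene-15-ketone (5R,8S,9S,10S,13S): ring D closed, C1 dioxolane, C6 OTBDPS, C11=C12
Conditions: 4,5-dimethyl-3-(2,4,6-trimethylphenyl)thiazol-3-ium perchlorate (20 mol %), K2CO3 (40 mol %), THF (0.02 M), 70 °C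
Reagents that add atoms: none
Why: Proposed new method: the carbene released from the thiazolium salt adds to the C15 aldehyde, which has no α-hydrogen, and proton transfer gives the Breslow intermediate with a nucleophilic C15. C15 then bonds to the near alkyne carbon C16 while the enol proton passes to C17 in a concerted ene-type (Conia-ene-like) transition state, and the alkoxide expels the carbene to leave the enone 29. The closest known reaction type is the N-heterocyclic-carbene-catalysed intramolecular hydroacylation of unactivated alkynes by aromatic aldehydes with an alkynyl ether side chain; an aliphatic α-quaternary aldehyde closing a bridged carbocycle is the untested part. Ring D closes 5-exo-dig: C15 on C8 and the ethynyl group on C13 are 1,3-cis on ring C and, when both axial, hold C15 within about 3 Å of C16 and side-on to the alkyne, whereas the 6-endo path to C17 would need an endocyclic double bond in a bridged ring. No stereocentre is created, since C8 and C13 are already set and C16 becomes trigonal. The step needs chemoselectivity against the C1 carbonyl, which is masked as the dioxolane because a free ketone would take the acyl anion in a five-membered crossed benzoin closure. It also needs selectivity against C11=C12, where attack would build a strained 7-norbornanone bridge and alkenes react far more slowly than alkynes in this manifold. Dimerisation is unlikely because the neopentyl aldehyde is too hindered for an intermolecular benzoin reaction, and dilution limits carbene or acyl-anion addition to the product enone.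

Step 18
Reactants: 29 tetracyclic 16-methylene-15-ketone
Product: 31 16-hydroxy-16-methyl-15-ketone (5R,8S,9S,10S,13S,16S): C1 dioxolane, C6 OTBDPS, C11=C12, via C16 hydroperoxide 30 (not isolated)
Conditions: Mn(dpm)3 (10 mol %), PhSiH3, O2 (1 atm), i-PrOH/CH2Cl2, 0 °C; then P(OEt)3
Reagents that add atoms: dioxygen, O=O
Why: Mukaiyama hydration by hydrogen-atom transfer: the manganese hydride gives H to C17, and the tertiary α-keto radical at C16 is trapped by O2; the phosphite reduces hydroperoxide 30. Oxygen should arrive on the exo face of ring D (toward C14, away from the C11=C12 bridge), which gives 16S; the isolated ring alkene is not a substrate under manganese conditions.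

Step 19
Reactants: 31 16-hydroxy-16-methyl-15-ketone with C11=C12
Product: 32 11,12-dihydro compound (5R,8S,9S,10S,13R,16S): C1 dioxolane, C6 OTBDPS
Conditions: H2 (1 atm), Pd/C, EtOAc, rt
Reagents that add atoms: none
Why: Heterogeneous hydrogenation of the cis-disubstituted ring alkene; nothing else is reducible and no stereocentre forms (the C13 descriptor changes only through substituent priorities).

Step 20
Reactants: 32 dioxolane of the saturated tetracycle
Product: 33 C1 ketone (5R,8S,9S,10S,13R,16S) with C6 OTBDPS
Conditions: 1 M HCl, THF, rt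
Reagents that add atoms: water, O
Why: Acid-catalysed hydrolysis of the dioxolane; the TBDPS ether, the lactone and the tertiary ketol should tolerate dilute acid at room temperature.

Step 21
Reactants: 33 C1 ketone with C6 OTBDPS
Product: 34 1-oxo-2-ene (5R,8S,9S,10S,13R,16S) with C6 OTBDPS, the silyl ether of the target
Conditions: IBX, DMSO, 75 °C
Reagents that add atoms: none
Why: IBX dehydrogenation of a ketone to the enone through its enol; only C2–C3 can react, because C10 and C4 are quaternary and the C15 ketone has no α-hydrogen. O6 is silylated because IBX would oxidise a free primary alcohol, and the tertiary alcohol is inert.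

Step 22
Reactants: 34 silyl ether of the target
Product: 35 CNP0530135.1, (5R,8S,9S,10S,13R,16S)
Conditions: HF·pyridine, THF/pyridine, 0 °C to rt
Reagents that add atoms: none
Why: Fluoride cleavage of the silyl ether under acidic, non-nucleophilic conditions, which should avoid oxa-Michael addition of O6 to C3 and retro-Claisen opening of the β-keto lactone.

## Compound list

1 | 4,4-dimethylcyclohexan-1-one | CC1(C)CCC(=O)CC1 | starting material
2 | dimethyl carbonate | COC(=O)OC | starting material
3 | methyl 5,5-dimethyl-2-oxocyclohexane-1-carboxylate | COC(=O)C1CC(C)(C)CCC1=O | intermediate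
4 | methyl 5,5-dimethyl-2-oxo-1-(phenylselanyl)cyclohexane-1-carboxylate | COC(=O)C1([Se]c2ccccc2)CC(C)(C)CCC1=O | intermediate (not isolated)
5 | methyl 5,5-dimethyl-2-oxo-1-(phenylseleninyl)cyclohexane-1-carboxylate | COC(=O)C1([Se](=O)c2ccccc2)CC(C)(C)CCC1=O | intermediate (not isolated)
6 | methyl 3,3-dimethyl-6-oxocyclohex-1-ene-1-carboxylate | COC(=O)C1=CC(C)(C)CCC1=O | intermediate
7 | (E)-(2-phenylethenyl)boronic acid | OB(O)/C=C/c1ccccc1 | starting material
8 | methyl (6S)-5,5-dimethyl-2-oxo-6-[(E)-2-phenylethenyl]cyclohexane-1-carboxylate | CC1(C)CCC(=O)C(C(=O)OC)[C@@H]1/C=C/c1ccccc1 | intermediate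
9 | 1-[(trimethylsilyl)ethynyl]-1,2-benziodoxol-3(1H)-one | C[Si](C)(C)C#CI1OC(=O)c2ccccc12 | starting material
10 | methyl (1S,6R)-1-ethynyl-5,5-dimethyl-2-oxo-6-[(E)-2-phenylethenyl]cyclohexane-1-carboxylate | CC1(C)CCC(=O)[C@](C#C)(C(=O)OC)[C@@H]1/C=C/c1ccccc1 | intermediate
11 | methyl (6S,7R)-6-ethynyl-8,8-dimethyl-7-[(E)-2-phenylethenyl]-1,4-dioxaspiro[4.5]decane-6-carboxylate | CC1(C)CCC2(OCCO2)[C@](C#C)(C(=O)OC)[C@@H]1/C=C/c1ccccc1 | intermediate
12 | [(6R,7R)-6-ethynyl-8,8-dimethyl-7-[(E)-2-phenylethenyl]-1,4-dioxaspiro[4.5]decan-6-yl]methanol | CC1(C)CCC2(OCCO2)[C@](C#C)(CO)[C@@H]1/C=C/c1ccccc1 | intermediate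
13 | 2-(diethoxyphosphoryl)acetic acid | CCOP(=O)(CC(=O)O)OCC | starting material
14 | [(6R,7R)-6-ethynyl-8,8-dimethyl-7-[(E)-2-phenylethenyl]-1,4-dioxaspiro[4.5]decan-6-yl]methyl 2-(diethoxyphosphoryl)acetate | CC1(C)CCC2(OCCO2)[C@](C#C)(COC(=O)CP(=O)(OCC)OCC)[C@@H]1/C=C/c1ccccc1 | intermediate
15 | [(6R,7R)-6-ethynyl-7-formyl-8,8-dimethyl-1,4-dioxaspiro[4.5]decan-6-yl]methyl 2-(diethoxyphosphoryl)acetate | CC1(C)CCC2(OCCO2)[C@](C#C)(COC(=O)CP(=O)(OCC)OCC)[C@@H]1C=O | intermediate (not isolated)
16 | [(6R,7R)-6-ethynyl-7-(hydroxymethyl)-8,8-dimethyl-1,4-dioxaspiro[4.5]decan-6-yl]methyl 2-(diethoxyphosphoryl)acetate | CC1(C)CCC2(OCCO2)[C@](C#C)(COC(=O)CP(=O)(OCC)OCC)[C@@H]1CO | intermediate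
17 | [(6R,7R)-7-{[tert-butyl(diphenyl)silyl]oxymethyl}-6-ethynyl-8,8-dimethyl-1,4-dioxaspiro[4.5]decan-6-yl]methyl 2-(diethoxyphosphoryl)acetate | CC1(C)CCC2(OCCO2)[C@](C#C)(COC(=O)CP(=O)(OCC)OCC)[C@@H]1CO[Si](c1ccccc1)(c1ccccc1)C(C)(C)C | intermediate
18 | [(6S,7R)-7-{[tert-butyl(diphenyl)silyl]oxymethyl}-8,8-dimethyl-6-[(E)-2-(4,4,5,5-tetramethyl-1,3,2-dioxaborolan-2-yl)ethenyl]-1,4-dioxaspiro[4.5]decan-6-yl]methyl 2-(diethoxyphosphoryl)acetate | CC1(C)CCC2(OCCO2)[C@](/C=C/B3OC(C)(C)C(C)(C)O3)(COC(=O)CP(=O)(OCC)OCC)[C@@H]1CO[Si](c1ccccc1)(c1ccccc1)C(C)(C)C | intermediate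
19 | (Z)-1,2-dichloroethene | Cl/C=C\Cl | starting material
20 | ethynyltrimethylsilane | C#C[Si](C)(C)C | starting material
21 | (Z)-(4-chlorobut-3-en-1-yn-1-yl)trimethylsilane | C[Si](C)(C)C#C/C=C\Cl | intermediate
22 | [(6S,7R)-7-{[tert-butyl(diphenyl)silyl]oxymethyl}-8,8-dimethyl-6-[(1E,3Z)-6-(trimethylsilyl)hexa-1,3-dien-5-yn-1-yl]-1,4-dioxaspiro[4.5]decan-6-yl]methyl 2-(diethoxyphosphoryl)acetate | CC1(C)CCC2(OCCO2)[C@](/C=C/C=C\C#C[Si](C)(C)C)(COC(=O)CP(=O)(OCC)OCC)[C@@H]1CO[Si](c1ccccc1)(c1ccccc1)C(C)(C)C | intermediate
23 | formaldehyde | C=O | starting material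
24 | [(6S,7R)-7-{[tert-butyl(diphenyl)silyl]oxymethyl}-8,8-dimethyl-6-[(1E,3Z)-6-(trimethylsilyl)hexa-1,3-dien-5-yn-1-yl]-1,4-dioxaspiro[4.5]decan-6-yl]methyl 2-(diethoxyphosphoryl)-3-hydroxypropanoate (C2 of the propanoate unassigned) | CC1(C)CCC2(OCCO2)[C@](/C=C/C=C\C#C[Si](C)(C)C)(COC(=O)C(CO)P(=O)(OCC)OCC)[C@@H]1CO[Si](c1ccccc1)(c1ccccc1)C(C)(C)C | intermediate (not isolated)
25 | [(6S,7R)-7-{[tert-butyl(diphenyl)silyl]oxymethyl}-8,8-dimethyl-6-[(1E,3Z)-6-(trimethylsilyl)hexa-1,3-dien-5-yn-1-yl]-1,4-dioxaspiro[4.5]decan-6-yl]methyl 2-(hydroxymethyl)prop-2-enoate | CC1(C)CCC2(OCCO2)[C@](/C=C/C=C\C#C[Si](C)(C)C)(COC(=O)C(=C)CO)[C@@H]1CO[Si](c1ccccc1)(c1ccccc1)C(C)(C)C | intermediate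
26 | tricyclic lactone (5R,8S,9S,10S,13S): C1 dioxolane, C6 OTBDPS, C11=C12, C8 CH2OH (C15), C13 C≡C–SiMe3; H9, C15 and the alkyne cis on ring C | CC1(C)CCC2(OCCO2)[C@]3(COC(=O)[C@@]4(CO)C[C@H](C#C[Si](C)(C)C)C=C[C@H]43)[C@@H]1CO[Si](c1ccccc1)(c1ccccc1)C(C)(C)C | intermediate
27 | tricyclic lactone (5R,8S,9S,10S,13S) as 26 with C13 ethynyl | CC1(C)CCC2(OCCO2)[C@]3(COC(=O)[C@@]4(CO)C[C@H](C#C)C=C[C@H]43)[C@@H]1CO[Si](c1ccccc1)(c1ccccc1)C(C)(C)C | intermediate
28 | tricyclic lactone (5R,8S,9S,10S,13S) with C8 formyl (C15) and C13 ethynyl, precursor of the key step | CC1(C)CCC2(OCCO2)[C@]3(COC(=O)[C@@]4(C=O)C[C@H](C#C)C=C[C@H]43)[C@@H]1CO[Si](c1ccccc1)(c1ccccc1)C(C)(C)C | intermediate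
29 | tetracyclic 16-methylene-15-ketone (5R,8S,9S,10S,13S), product of the key step | CC1(C)CCC2(OCCO2)[C@]3(COC(=O)[C@@]45C[C@@H](C=C[C@H]43)C(=C)C5=O)[C@@H]1CO[Si](c1ccccc1)(c1ccccc1)C(C)(C)C | intermediate
30 | 16-hydroperoxy-16-methyl-15-ketone (16S), C11=C12 | CC1(C)CCC2(OCCO2)[C@]3(COC(=O)[C@@]45C[C@@H](C=C[C@H]43)[C@](C)(OO)C5=O)[C@@H]1CO[Si](c1ccccc1)(c1ccccc1)C(C)(C)C | intermediate (not isolated)
31 | 16-hydroxy-16-methyl-15-ketone (5R,8S,9S,10S,13S,16S), C11=C12 | CC1(C)CCC2(OCCO2)[C@]3(COC(=O)[C@@]45C[C@@H](C=C[C@H]43)[C@](C)(O)C5=O)[C@@H]1CO[Si](c1ccccc1)(c1ccccc1)C(C)(C)C | intermediate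
32 | 11,12-dihydro compound (5R,8S,9S,10S,13R,16S), C1 dioxolane, C6 OTBDPS | CC1(C)CCC2(OCCO2)[C@]3(COC(=O)[C@@]45C[C@@H](CC[C@H]43)[C@](C)(O)C5=O)[C@@H]1CO[Si](c1ccccc1)(c1ccccc1)C(C)(C)C | intermediate
33 | C1 ketone (5R,8S,9S,10S,13R,16S), C6 OTBDPS | CC1(C)CCC(=O)[C@]2(COC(=O)[C@@]34C[C@@H](CC[C@H]32)[C@](C)(O)C4=O)[C@@H]1CO[Si](c1ccccc1)(c1ccccc1)C(C)(C)C | intermediate
34 | 6-O-TBDPS ether of the target (1-oxo-2-ene) | CC1(C)C=CC(=O)[C@]2(COC(=O)[C@@]34C[C@@H](CC[C@H]32)[C@](C)(O)C4=O)[C@@H]1CO[Si](c1ccccc1)(c1ccccc1)C(C)(C)C | intermediate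
35 | CNP0530135.1, (5R,8S,9S,10S,13R,16S) | CC1(C)C=CC(=O)[C@]2(COC(=O)[C@@]34C[C@@H](CC[C@H]32)[C@](C)(O)C4=O)[C@@H]1CO | target

## Step count and least certain steps

Total: 22 steps. Longest linear sequence: 21 steps (steps 1–10 and 12–22, from 1 to 35); step 11 is the side branch.

**Step 17 (key step, Proposed new method).** The Breslow intermediate may form slowly at a neopentyl aldehyde. The formyl group may be lost by retro-Claisen cleavage of the β-formyl lactone through the carbene adduct or traces of hydroxide. The product enone may be consumed by conjugate addition of the carbene or of a second acyl anion. The fallback uses known radical chemistry and sets out from 28. SmI2 with HMPA and t-BuOH in THF should reduce the aldehyde to its ketyl radical, which closes onto C16 in the same 5-exo-dig sense. The vinyl radical takes a hydrogen atom from the solvent and gives the 15-hydroxy-16-methylene compound F1 (either C15 epimer serves). Oxidation of this allylic alcohol with MnO2 or Dess–Martin periodinane comes back to the route at 29.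

**Step 14.** The carbonyl-endo preference may erode, because the 1,1-disubstituted dienophile puts its CH2OH group endo in the competing transition state; this would give the trans-fused lactone with C15 trans to the alkyne. The diene may also add slowly, since it carries an inside substituent, or on the face that places the arm next to C5. The fallback sets out from 22. NaH and one equivalent of monomeric formaldehyde give, by a plain Horner–Wadsworth–Emmons reaction, the unsubstituted acrylate F2. Its intramolecular Diels–Alder reaction (a less hindered, monosubstituted dienophile) gives the lactone F3, in which C8 still carries hydrogen, so the ring-fusion outcome of the cycloaddition no longer matters. LDA and then monomeric formaldehyde hydroxymethylate the lactone enolate on the face cis to H9, as angular alkylations of fused enolates do, and this comes back to the route at 26. C8 is then set by alkylation and not by the endo rule.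

**Step 3.** Turnover may be low because the product is a chelating β-keto ester and the β-carbon is neopentyl. Protodeboronation may outrun addition, and enantioselectivity may be poor for an acceptor with two carbonyl groups. The fallback replaces catalyst control by an auxiliary and sets out from 3:
- Exchange of the ester with (1R,2S,5R)-8-phenylmenthol (toluene, reflux, removal of methanol) gives the auxiliary ester F4.
- Selenenylation and selenoxide elimination as in step 2, through the selenide F5 and the selenoxide F6, give the alkylidene keto ester F7.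
- Copper-catalysed addition of (E)-styrylmagnesium bromide (CuBr·SMe2, THF, −78 °C) on the enone face left open by the phenyl group gives the adduct F8.
- Exchange of the auxiliary for methanol (MeOH, DMAP, toluene, 100 °C, through the acylketene) comes back to the route at 8.

**Step 18.** Facial selectivity at the planar C16 radical may be poor, because the unsaturated C11=C12 bridge shields the endo face less than a saturated one would. The radical may also be reduced before it captures oxygen. The fallback sets out from 29. Hydrogenation (H2, Pd/C) saturates C16=C17 and C11=C12 together and gives the 16-methyl ketone F9 (both C16 epimers are usable). Its potassium enolate (KHMDS, THF, −78 °C; C16 is the only enolisable position) is hydroxylated by 2-(phenylsulfonyl)-3-phenyloxaziridine from the exo face. This comes back to the route at 32, and steps 18 and 19 are left out.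

## Further compounds

F1 | step 17 | 15-hydroxy-16-methylene tetracycle (C15 epimers), C1 dioxolane, C6 OTBDPS, C11=C12 | CC1(C)CCC2(OCCO2)[C@]3(COC(=O)[C@@]45C[C@@H](C=C[C@H]43)C(=C)C5O)[C@@H]1CO[Si](c1ccccc1)(c1ccccc1)C(C)(C)C
F2 | step 14 | [(6S,7R)-7-{[tert-butyl(diphenyl)silyl]oxymethyl}-8,8-dimethyl-6-[(1E,3Z)-6-(trimethylsilyl)hexa-1,3-dien-5-yn-1-yl]-1,4-dioxaspiro[4.5]decan-6-yl]methyl prop-2-enoate | CC1(C)CCC2(OCCO2)[C@](/C=C/C=C\C#C[Si](C)(C)C)(COC(=O)C=C)[C@@H]1CO[Si](c1ccccc1)(c1ccccc1)C(C)(C)C
F3 | step 14 | tricyclic lactone as 26 but with hydrogen on C8 (C8 unassigned) | CC1(C)CCC2(OCCO2)[C@]3(COC(=O)C4C[C@H](C#C[Si](C)(C)C)C=C[C@H]43)[C@@H]1CO[Si](c1ccccc1)(c1ccccc1)C(C)(C)C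
F4 | step 3 | (1R,2S,5R)-5-methyl-2-(2-phenylpropan-2-yl)cyclohexyl 5,5-dimethyl-2-oxocyclohexane-1-carboxylate | C[C@@H]1CC[C@H]([C@@H](C1)OC(=O)C1CC(C)(C)CCC1=O)C(C)(C)c1ccccc1
F5 | step 3 | (1R,2S,5R)-5-methyl-2-(2-phenylpropan-2-yl)cyclohexyl 5,5-dimethyl-2-oxo-1-(phenylselanyl)cyclohexane-1-carboxylate | C[C@@H]1CC[C@H]([C@@H](C1)OC(=O)C1([Se]c2ccccc2)CC(C)(C)CCC1=O)C(C)(C)c1ccccc1
F6 | step 3 | (1R,2S,5R)-5-methyl-2-(2-phenylpropan-2-yl)cyclohexyl 5,5-dimethyl-2-oxo-1-(phenylseleninyl)cyclohexane-1-carboxylate | C[C@@H]1CC[C@H]([C@@H](C1)OC(=O)C1([Se](=O)c2ccccc2)CC(C)(C)CCC1=O)C(C)(C)c1ccccc1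
F7 | step 3 | (1R,2S,5R)-5-methyl-2-(2-phenylpropan-2-yl)cyclohexyl 3,3-dimethyl-6-oxocyclohex-1-ene-1-carboxylate | C[C@@H]1CC[C@H]([C@@H](C1)OC(=O)C1=CC(C)(C)CCC1=O)C(C)(C)c1ccccc1
F8 | step 3 | (1R,2S,5R)-5-methyl-2-(2-phenylpropan-2-yl)cyclohexyl (6S)-5,5-dimethyl-2-oxo-6-[(E)-2-phenylethenyl]cyclohexane-1-carboxylate | C[C@@H]1CC[C@H]([C@@H](C1)OC(=O)C1C(=O)CCC(C)(C)[C@H]1/C=C/c1ccccc1)C(C)(C)c1ccccc1
F9 | step 18 | saturated 16-methyl-15-ketone (C16 epimers), C1 dioxolane, C6 OTBDPS | CC1(C)CCC2(OCCO2)[C@]3(COC(=O)[C@@]45C[C@@H](CC[C@H]43)C(C)C5=O)[C@@H]1CO[Si](c1ccccc1)(c1ccccc1)C(C)(C)C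
A1 | alternative 1 | ring A enone with C2 ketone, C1=C10, C10 vinyl and O6 (bromomethyl)dimethylsilyl ether | CC1(C)CC(=O)C=C(C=C)[C@@H]1CO[Si](C)(C)CBr
A2 | alternative 1 | cis-fused siloxane with quaternary C10 (C10 vinyl, C2 ketone) | CC1(C)CC(=O)C[C@]2(C=C)C[Si](C)(C)OC[C@H]12
A3 | alternative 2 | ring A (E,Z)-dienyne with C1 ketone and O20 2-(silyloxymethyl)acrylate | CC1(C)CCC(=O)[C@](/C=C/C=C\C#C[Si](C)(C)C)(COC(=O)C(=C)CO[Si](C)(C)C(C)(C)C)[C@@H]1CO[Si](C)(C)C(C)(C)C
A4 | alternative 2 | tricyclic lactone with C1 ketone, C13 (trimethylsilyl)ethynyl and silyl ethers on O15 and O6 | CC1(C)CCC(=O)[C@]2(COC(=O)[C@@]3(CO[Si](C)(C)C(C)(C)C)C[C@H](C#C[Si](C)(C)C)C=C[C@H]32)[C@@H]1CO[Si](C)(C)C(C)(C)C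
A5 | alternative 3 | spiro 2-acyl unsaturated lactone (C8=C9, S-ethyl thioester on C8) | CC1(C)CCC(=O)[C@]2(COC(=O)C(C(=O)SCC)=C2)[C@@H]1CO[Si](C)(C)C(C)(C)C
A6 | alternative 3 | buta-1,3-diene | C=CC=C
A7 | alternative 3 | cis-fused cyclohexene lactone with quaternary C8 (thioester, C12=C13) | CC1(C)CCC(=O)[C@]2(COC(=O)[C@@]3(C(=O)SCC)CC=CC[C@H]32)[C@@H]1CO[Si](C)(C)C(C)(C)C
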